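**Retrosynthetic overview**
1. Feature: ring B, the 3,4-dihydroxy-5-methoxyphenyl ring (C1' bonded to C7, oxygens on C3', C4', C5'), is a 5-alkylpyrogallol. Its C3'-O and C5'-O are mirror-related across the C1'-C4' axis, so it equals an aromatised 2-alkoxy-5-alkylcyclohexane-1,3-dione.
2. Ring B is the only ring made (ring A, the guaiacyl ring, is bought). It is cut at C6'-C1' and C4'-C5' into dimethyl malonate and an E-enone whose carbonyl carries CH2OBn.
3. The enone C1'=C2' bond comes from cross metathesis of a terminal alkene holding C1-C7 with 1-(benzyloxy)but-3-en-2-one.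
4. The C3-C4 bond comes from a lithiated dithiane (ring A, C1-C3) and (R)-1,2-epoxy-5-hexene, whose resolved carbinol carbon becomes C5.
5. After the annulation: decarboxylation, one enol O-methylation (breaks the C3'/C5' symmetry), dehydrogenation to the phenol, acid unmasking of C3 and C5, hydrogenolysis.

Key step: step 11

Remarks:
- C1-C7 number the heptane chain from ring A. C1'-C6' number ring B.
- Z stands for the side chain (3R)-4-(2-{2-[4-(benzyloxy)-3-methoxyphenyl]ethyl}-1,3-dioxolan-2-yl)-3-[(tert-butyldimethylsilyl)oxy]butyl, bonded through its C1 (= C7).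
- Assumption: all intermediates with a non-aromatic ring B are carried as mixtures of ring epimers and enol tautomers. They are drawn in the keto form without ring descriptors, because these centres vanish on aromatisation.

Step 1
Reactants: 1 3-(4-hydroxy-3-methoxyphenyl)propanoic acid (dihydroferulic acid)
Product: 2 benzyl 3-[4-(benzyloxy)-3-methoxyphenyl]propanoate
Conditions: BnBr (2.4 equiv), K2CO3 (3 equiv), DMF, 60 °C
Reagents that add atoms: benzyl bromide BrCc1ccccc1
Why: Williamson ether synthesis and carboxylate O-alkylation run together, so the phenol gains a benzyl ether that lasts until the final hydrogenolysis and the acid becomes an ester ready for partial reduction.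

Step 2
Reactants: 2 benzyl 3-[4-(benzyloxy)-3-methoxyphenyl]propanoate
Product: 3 3-[4-(benzyloxy)-3-methoxyphenyl]propanal
Conditions: i-Bu2AlH (1.1 equiv), CH2Cl2, -78 °C; aq KNaC4H4O6
Reagents that add atoms: none
Why: Partial ester reduction with i-Bu2AlH stops at the aldehyde because the aluminium hemiacetal is stable at -78 °C and collapses only on aqueous work-up, and the aryl benzyl ether is inert.

Step 3
Reactants: 3 3-[4-(benzyloxy)-3-methoxyphenyl]propanal
Product: 4 2-{2-[4-(benzyloxy)-3-methoxyphenyl]ethyl}-1,3-dithiane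
Conditions: HS(CH2)3SH (1.1 equiv), BF3·OEt2 (0.2 equiv), CH2Cl2, 0 °C to rt
Reagents that add atoms: propane-1,3-dithiol SCCCS
Why: Lewis acid catalysed dithioacetalisation prepares the aldehyde carbon (C3) for Corey-Seebach umpolung, and substoichiometric BF3·OEt2 at 0 °C is too mild to cleave the aryl benzyl ether.

Step 4
Reactants: 5 rac-2-(but-3-en-1-yl)oxirane (1,2-epoxy-5-hexene)
Product: 6 (R)-2-(but-3-en-1-yl)oxirane
Conditions: (R,R)-(salen)Co(OAc) (0.5 mol%; salen = N,N'-bis(3,5-di-tert-butylsalicylidene)cyclohexane-1,2-diamine dianion), H2O (0.55 equiv), neat, 0 °C to rt; distillation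
Reagents that add atoms: none
Why: In the Jacobsen hydrolytic kinetic resolution the (R,R) complex of trivalent cobalt hydrates the S epoxide much faster, so past half conversion the volatile epoxide that remains should be the R enantiomer, which fixes the configuration of C5.

Step 5
Reactants: 4 2-{2-[4-(benzyloxy)-3-methoxyphenyl]ethyl}-1,3-dithiane; 6 (R)-2-(but-3-en-1-yl)oxirane
Product: 8 (2R)-1-(2-{2-[4-(benzyloxy)-3-methoxyphenyl]ethyl}-1,3-dithian-2-yl)hex-5-en-2-ol, via 2-lithiodithiane 7 (not isolated)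
Conditions: n-BuLi (1.05 equiv), THF, -25 °C, 2 h; then 6 (1.2 equiv), -25 to 0 °C; H2O
Reagents that add atoms: none
Why: In this Corey-Seebach alkylation the dithiane anion opens the monosubstituted epoxide by SN2 attack at the free CH2 (C3-C4 bond), so the C-O stereocentre is untouched and R in 6 becomes R at C5.

Step 6
Reactants: 8 (2R)-1-(2-{2-[4-(benzyloxy)-3-methoxyphenyl]ethyl}-1,3-dithian-2-yl)hex-5-en-2-ol
Product: 9 tert-butyl{[(2R)-1-(2-{2-[4-(benzyloxy)-3-methoxyphenyl]ethyl}-1,3-dithian-2-yl)hex-5-en-2-yl]oxy}dimethylsilane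
Conditions: TBSOTf (1.3 equiv), 2,6-lutidine (2 equiv), CH2Cl2, 0 °C
Reagents that add atoms: tert-butyldimethylsilyl triflate CC(C)(C)[Si](C)(C)OS(=O)(=O)C(F)(F)F
Why: Silyl triflate silylation overcomes the crowding next to the quaternary dithiane carbon and reacts at oxygen only, so C5 keeps its configuration and gains a base-stable ether.

Step 7
Reactants: 9 tert-butyl{[(2R)-1-(2-{2-[4-(benzyloxy)-3-methoxyphenyl]ethyl}-1,3-dithian-2-yl)hex-5-en-2-yl]oxy}dimethylsilane
Product: 10 tert-butyl{[(2R)-1-(2-{2-[4-(benzyloxy)-3-methoxyphenyl]ethyl}-1,3-dioxolan-2-yl)hex-5-en-2-yl]oxy}dimethylsilane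
Conditions: PhI(OCOCF3)2 (1.5 equiv), HOCH2CH2OH (20 equiv), MeCN/CH2Cl2, 0 °C, 20 min; aq NaHCO3
Reagents that add atoms: ethane-1,2-diol OCCO
Why: In this oxidative dithiane-to-acetal exchange the hypervalent iodine reagent activates sulfur far faster than it touches the alkene or the aryl ethers, and the diol captures the thionium ion, so sulfur is gone before the ruthenium and palladium steps and the beta-silyloxy ketone is never set free.

Step 8
Reactants: 11 (benzyloxy)acetyl chloride
Product: 12 2-(benzyloxy)-N-methoxy-N-methylacetamide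
Conditions: MeNH(OMe)·HCl (1.1 equiv), Et3N (2.3 equiv), CH2Cl2, 0 °C to rt
Reagents that add atoms: N,O-dimethylhydroxylamine hydrochloride CNOC.Cl
Why: N-acylation of the hydroxylamine by the acid chloride gives the Weinreb amide cleanly, and the benzyl ether is a spectator.

Step 9
Reactants: 12 2-(benzyloxy)-N-methoxy-N-methylacetamide
Product: 13 1-(benzyloxy)but-3-en-2-one
Conditions: CH2=CHMgBr (1.3 equiv), THF, -78 to 0 °C; poured into cold 1 M HCl; used at once
Reagents that add atoms: vinylmagnesium bromide C=C[Mg]Br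
Why: In the Weinreb ketone synthesis the chelated tetrahedral adduct prevents a second addition, and the inverse quench into cold acid protonates the released amine before it can add to the new vinyl ketone.

Step 10
Reactants: 10 tert-butyl{[(2R)-1-(2-{2-[4-(benzyloxy)-3-methoxyphenyl]ethyl}-1,3-dioxolan-2-yl)hex-5-en-2-yl]oxy}dimethylsilane; 13 1-(benzyloxy)but-3-en-2-one
Product: 14 (3E,7R)-1-(benzyloxy)-8-(2-{2-[4-(benzyloxy)-3-methoxyphenyl]ethyl}-1,3-dioxolan-2-yl)-7-[(tert-butyldimethylsilyl)oxy]oct-3-en-2-one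
Conditions: 13 (2.5 equiv), second-generation Hoveyda-Grubbs catalyst (H2IMes)Cl2Ru(=CH-C6H4-2-O-i-Pr) (4 mol%), CH2Cl2, 40 °C
Reagents that add atoms: none
Why: Olefin cross metathesis between an unhindered terminal alkene and an electron-poor vinyl ketone that homodimerises slowly favours the cross product as the E-enone, is driven by loss of ethene, and tolerates ketal, silyl ether and benzyl ethers.

Step 11
Reactants: 14 (3E,7R)-1-(benzyloxy)-8-(2-{2-[4-(benzyloxy)-3-methoxyphenyl]ethyl}-1,3-dioxolan-2-yl)-7-[(tert-butyldimethylsilyl)oxy]oct-3-en-2-one; 15 dimethyl malonate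
Product: 17 methyl 3-(benzyloxy)-2,4-dioxo-6-Z-cyclohexane-1-carboxylate, via Michael adduct 16 (not isolated)
Conditions: 15 (1.3 equiv), NaOMe (1.5 equiv), MeOH/THF, Ar, rt then 65 °C; 0 °C, cold 1 M HCl to pH 4, EtOAc
Reagents that add atoms: none
Why: Proposed new method: methoxide forms the malonate anion, which adds 1,4 to the E-enone (C6'-C1' bond); proton exchange in methanol then delivers the ketone enolate at the benzyloxy-bearing carbon C4', which attacks the nearer malonate ester and expels methoxide (C4'-C5' bond). The closest known reaction type is the Michael-Claisen annulation of malonates with alkenyl methyl or alkenyl alkyl ketones (dimedone and olivetol type), and C-acylation of alpha-alkoxy ketone enolates at the oxygenated carbon is known from Baker-Venkataraman chemistry of omega-methoxyacetophenones, but the tandem process with an alkoxy group on the nucleophilic carbon has not been shown. Ring B closes in the 6-(enolendo)-exo-trig mode, and the otherwise reversible sequence is pulled forward by deprotonation of the 2-alkoxy-1,3-dione, which is many pK units more acidic than methanol. C1', C4' and C6' form without control as a mixture, which is harmless because C4' and C6' are enolisable, C1' has no influence on later steps and all three become sp2 carbons by step 15, while C5 lies outside the reacting array and keeps its R configuration. The step needs 1,4- over 1,2-addition, secured by the soft, stabilised malonate anion under equilibrating conditions, and closure through C4' rather than C2', secured because the C2' enolate could only build a four-membered ring. The C5 silyl ether and the C3 dioxolane remove the beta-hydroxy ketone motif, so retro-aldol and elimination along C3-C5 cannot compete.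

Step 12
Reactants: 17 methyl 3-(benzyloxy)-2,4-dioxo-6-Z-cyclohexane-1-carboxylate
Product: 19 2-(benzyloxy)-5-Z-cyclohexane-1,3-dione, via keto acid 18 (not isolated)
Conditions: 2 M aq NaOH (4 equiv), MeOH, 60 °C; 0 °C, 1 M HCl to pH 4-5 under toluene; separated toluene layer, 80 °C
Reagents that add atoms: none
Why: Saponification followed by beta-keto acid decarboxylation through the cyclic six-membered transition state is the classical end of dimedone-type syntheses, the dione sits as its enolate in base and so resists retro-Claisen cleavage, and a brief cold acidification with heating only in the separated organic layer should spare dioxolane and silyl ether.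

Step 13
Reactants: 19 2-(benzyloxy)-5-Z-cyclohexane-1,3-dione
Product: 20 2-(benzyloxy)-3-methoxy-5-Z-cyclohex-2-en-1-one (both ring C5 epimers)
Conditions: Me3SiCHN2 (1.5 equiv), toluene/MeOH 4:1, 0 °C to rt
Reagents that add atoms: trimethylsilyldiazomethane C[Si](C)(C)C=[N+]=[N-]
Why: Diazoalkane O-methylation of the acidic enol proceeds by proton transfer and collapse of the ion pair at oxygen under neutral conditions, and since the two carbonyls of 19 are constitutionally equivalent either oxygen gives the same vinylogous ester, whose two ring epimers converge in step 15.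

Step 14
Reactants: 20 2-(benzyloxy)-3-methoxy-5-Z-cyclohex-2-en-1-one
Product: 22 {[6-(benzyloxy)-5-methoxy-3-Z-cyclohexa-1,5-dien-1-yl]oxy}trimethylsilane, via lithium dienolate 21 (not isolated)
Conditions: LiN(i-Pr)2 (1.3 equiv), THF, -78 °C; Me3SiCl (1.6 equiv), -78 to 0 °C; pentane, cold aq NaHCO3; used crude
Reagents that add atoms: chlorotrimethylsilane C[Si](C)(C)Cl
Why: Kinetic deprotonation of a vinylogous ester takes place at the alpha' carbon C2' (Stork-Danheiser regiochemistry) and O-silylation traps the cross-conjugated dienolate, while any extended dienolate would lead to the same phenol in the next step.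

Step 15
Reactants: 22 {[6-(benzyloxy)-5-methoxy-3-Z-cyclohexa-1,5-dien-1-yl]oxy}trimethylsilane
Product: 24 2-(benzyloxy)-3-methoxy-5-Z-phenol, via 4H-dienone 23 (not isolated)
Conditions: Pd(OAc)2 (1.05 equiv), MeCN, rt
Reagents that add atoms: none
Why: In the Saegusa-Ito oxidation divalent palladium replaces silicon to give the oxo-allyl complex at C2', beta-hydride elimination of the C1' hydrogen gives the cyclohexa-2,5-dienone, and this keto tautomer goes over to the phenol with the acetic acid formed, under conditions that leave benzyl ethers, silyl ether and dioxolane alone.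

Step 16
Reactants: 24 2-(benzyloxy)-3-methoxy-5-Z-phenol
Product: 26 (5R)-7-[4-(benzyloxy)-3-hydroxy-5-methoxyphenyl]-1-[4-(benzyloxy)-3-methoxyphenyl]-5-hydroxyheptan-3-one, via silyloxy ketone 25 (not isolated)
Conditions: 2 M aq HCl/THF 1:4, rt
Reagents that add atoms: water O
Why: Acid hydrolysis should remove the dioxolane first and the secondary silyl ether next in one operation, dilute acid at room temperature is too mild to dehydrate a gingerol-type beta-hydroxy ketone at a useful rate, the aryl benzyl ethers are inert, and the C5-O bond is never broken.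

Step 17
Reactants: 26 (5R)-7-[4-(benzyloxy)-3-hydroxy-5-methoxyphenyl]-1-[4-(benzyloxy)-3-methoxyphenyl]-5-hydroxyheptan-3-one
Product: 27 (5R)-7-(3,4-dihydroxy-5-methoxyphenyl)-5-hydroxy-1-(4-hydroxy-3-methoxyphenyl)heptan-3-one (CNP0183620.1)
Conditions: H2 (1 atm), 10% Pd/C, EtOAc/EtOH, rt; filtered and concentrated under Ar
Reagents that add atoms: none
Why: Catalytic hydrogenolysis cleaves both aryl benzyl ethers under neutral conditions that do not reduce the dialkyl ketone, do not affect the non-benzylic C5 carbinol, and release the oxidation-sensitive catechol only at the very end.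

**Compound list**
1 | 3-(4-hydroxy-3-methoxyphenyl)propanoic acid (dihydroferulic acid) | COc1cc(CCC(=O)O)ccc1O | starting material
2 | benzyl 3-[4-(benzyloxy)-3-methoxyphenyl]propanoate | COc1cc(CCC(=O)OCc2ccccc2)ccc1OCc1ccccc1 | intermediate
3 | 3-[4-(benzyloxy)-3-methoxyphenyl]propanal | COc1cc(CCC=O)ccc1OCc1ccccc1 | intermediate
4 | 2-{2-[4-(benzyloxy)-3-methoxyphenyl]ethyl}-1,3-dithiane | COc1cc(CCC2SCCCS2)ccc1OCc1ccccc1 | intermediate
5 | rac-2-(but-3-en-1-yl)oxirane (1,2-epoxy-5-hexene) | C=CCCC1CO1 | starting material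
6 | (R)-2-(but-3-en-1-yl)oxirane | C=CCC[C@@H]1CO1 | intermediate
7 | 2-lithio derivative of dithiane 4 | [Li]C1(CCc2ccc(OCc3ccccc3)c(OC)c2)SCCCS1 | intermediate
8 | (2R)-1-(2-{2-[4-(benzyloxy)-3-methoxyphenyl]ethyl}-1,3-dithian-2-yl)hex-5-en-2-ol | COc1cc(CCC2(C[C@H](O)CCC=C)SCCCS2)ccc1OCc1ccccc1 | intermediate
9 | TBS ether of 8, (R) | COc1cc(CCC2(C[C@H](O[Si](C)(C)C(C)(C)C)CCC=C)SCCCS2)ccc1OCc1ccccc1 | intermediate
10 | dioxolane alkene, (R): tert-butyl{[(2R)-1-(2-{2-[4-(benzyloxy)-3-methoxyphenyl]ethyl}-1,3-dioxolan-2-yl)hex-5-en-2-yl]oxy}dimethylsilane | COc1cc(CCC2(C[C@H](O[Si](C)(C)C(C)(C)C)CCC=C)OCCO2)ccc1OCc1ccccc1 | intermediate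
11 | (benzyloxy)acetyl chloride | O=C(Cl)COCc1ccccc1 | starting material
12 | 2-(benzyloxy)-N-methoxy-N-methylacetamide | CON(C)C(=O)COCc1ccccc1 | intermediate
13 | 1-(benzyloxy)but-3-en-2-one | C=CC(=O)COCc1ccccc1 | intermediate
14 | (3E,7R)-1-(benzyloxy)-8-(2-{2-[4-(benzyloxy)-3-methoxyphenyl]ethyl}-1,3-dioxolan-2-yl)-7-[(tert-butyldimethylsilyl)oxy]oct-3-en-2-one | COc1cc(CCC2(C[C@H](O[Si](C)(C)C(C)(C)C)CC/C=C/C(=O)COCc3ccccc3)OCCO2)ccc1OCc1ccccc1 | intermediate
15 | dimethyl malonate | COC(=O)CC(=O)OC | starting material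
16 | dimethyl 2-[4-(benzyloxy)-3-oxo-1-Z-butyl]malonate (Michael adduct) | COc1cc(CCC2(C[C@H](O[Si](C)(C)C(C)(C)C)CCC(CC(=O)COCc3ccccc3)C(C(=O)OC)C(=O)OC)OCCO2)ccc1OCc1ccccc1 | intermediate
17 | methyl 3-(benzyloxy)-2,4-dioxo-6-Z-cyclohexane-1-carboxylate | COc1cc(CCC2(C[C@H](O[Si](C)(C)C(C)(C)C)CCC3CC(=O)C(OCc4ccccc4)C(=O)C3C(=O)OC)OCCO2)ccc1OCc1ccccc1 | intermediate
18 | 3-(benzyloxy)-2,4-dioxo-6-Z-cyclohexane-1-carboxylic acid | COc1cc(CCC2(C[C@H](O[Si](C)(C)C(C)(C)C)CCC3CC(=O)C(OCc4ccccc4)C(=O)C3C(=O)O)OCCO2)ccc1OCc1ccccc1 | intermediate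
19 | 2-(benzyloxy)-5-Z-cyclohexane-1,3-dione | COc1cc(CCC2(C[C@H](O[Si](C)(C)C(C)(C)C)CCC3CC(=O)C(OCc4ccccc4)C(=O)C3)OCCO2)ccc1OCc1ccccc1 | intermediate
20 | 2-(benzyloxy)-3-methoxy-5-Z-cyclohex-2-en-1-one | COc1cc(CCC2(C[C@H](O[Si](C)(C)C(C)(C)C)CCC3CC(=O)C(OCc4ccccc4)=C(OC)C3)OCCO2)ccc1OCc1ccccc1 | intermediate
21 | lithium cross-conjugated dienolate of 20 (O-Li on C3', double bonds C2'=C3' and C4'=C5') | COc1cc(CCC2(C[C@H](O[Si](C)(C)C(C)(C)C)CCC3C=C(O[Li])C(OCc4ccccc4)=C(OC)C3)OCCO2)ccc1OCc1ccccc1 | intermediate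
22 | {[6-(benzyloxy)-5-methoxy-3-Z-cyclohexa-1,5-dien-1-yl]oxy}trimethylsilane | COc1cc(CCC2(C[C@H](O[Si](C)(C)C(C)(C)C)CCC3C=C(O[Si](C)(C)C)C(OCc4ccccc4)=C(OC)C3)OCCO2)ccc1OCc1ccccc1 | intermediate
23 | 2-(benzyloxy)-3-methoxy-5-Z-cyclohexa-2,5-dien-1-one | COc1cc(CCC2(C[C@H](O[Si](C)(C)C(C)(C)C)CCC3=CC(=O)C(OCc4ccccc4)=C(OC)C3)OCCO2)ccc1OCc1ccccc1 | intermediate
24 | 2-(benzyloxy)-3-methoxy-5-Z-phenol | COc1cc(CCC2(C[C@H](O[Si](C)(C)C(C)(C)C)CCc3cc(O)c(OCc4ccccc4)c(OC)c3)OCCO2)ccc1OCc1ccccc1 | intermediate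
25 | (5R)-7-[4-(benzyloxy)-3-hydroxy-5-methoxyphenyl]-1-[4-(benzyloxy)-3-methoxyphenyl]-5-[(tert-butyldimethylsilyl)oxy]heptan-3-one | COc1cc(CCC(=O)C[C@H](O[Si](C)(C)C(C)(C)C)CCc2cc(O)c(OCc3ccccc3)c(OC)c2)ccc1OCc1ccccc1 | intermediate
26 | (5R)-7-[4-(benzyloxy)-3-hydroxy-5-methoxyphenyl]-1-[4-(benzyloxy)-3-methoxyphenyl]-5-hydroxyheptan-3-one | COc1cc(CCC(=O)C[C@H](O)CCc2cc(O)c(OCc3ccccc3)c(OC)c2)ccc1OCc1ccccc1 | intermediate
27 | (5R)-7-(3,4-dihydroxy-5-methoxyphenyl)-5-hydroxy-1-(4-hydroxy-3-methoxyphenyl)heptan-3-one | COc1cc(CCC(=O)C[C@H](O)CCc2cc(O)c(O)c(OC)c2)ccc1O | target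

**Total step count:** 17. **Longest linear sequence:** 14 steps (1, 2, 3, 5, 6, 7, 10, 11, 12, 13, 14, 15, 16, 17).

**Steps most likely to fail**

1. **Step 11** (bears the label).
   - What may go wrong: the sequence may halt after the conjugate addition. Retro-Michael cleavage and base-induced self-condensation of the alkoxy ketone may also overtake the slower acylation at the hindered, oxygen-substituted enolate carbon.
   - Fallback (known chemistry only; the C4' oxygen is introduced after ring B is closed): it sets out from 10 and comes back at 19. Cross metathesis of 10 with but-3-en-2-one under the conditions of step 10 gives the methyl enone F1. The classical annulation with 15 and NaOMe in MeOH passes through the Michael adduct F2 and gives the keto ester F3. Saponification and decarboxylation as in step 12 pass through the keto acid F4 and give the 5-substituted cyclohexane-1,3-dione F5. Regitz diazo transfer (4-acetamidobenzenesulfonyl azide, Et3N, MeCN) gives the 2-diazo-1,3-dione F6. Carbenoid O-H insertion into benzyl alcohol (Rh2(OAc)4 1 mol%, BnOH 5 equiv, benzene, 60 °C) then gives 19.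

2. **Step 12.**
   - What may go wrong: the dioxolane or the silyl ether may be lost while the medium is acidified. Ring opening by retro-Claisen attack of hot hydroxide is also possible.
   - Fallback (the ester is removed by palladium catalysis at neutral pH instead of by hydrolysis): it sets out from 14 and comes back at 19. The annulation is run with diallyl malonate and NaOCH2CH=CH2 in allyl alcohol/THF. It passes through the diallyl Michael adduct F7 and gives the allyl keto ester F8. Tsuji-type deallylation (Pd(PPh3)4 5 mol%, morpholine 10 equiv, THF, rt to 40 °C) ionises the allyl ester on zerovalent palladium. The large excess of morpholine traps the allyl fragment ahead of the hindered dione. The carboxylate form of 18 then loses CO2 to give 19.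

3. **Step 15.**
   - What may go wrong: the acetic acid formed may protodesilylate the dienol ether back to the enone. Metal may also deposit early, before beta-hydride elimination is complete.
   - Fallback (chalcogen syn-elimination instead of palladium dehydrosilylation): it sets out from 20 and comes back at 24. The dienolate 21 (LiN(i-Pr)2, THF, -78 °C) is trapped with PhSeCl to give the alpha'-phenylselanyl enone F9. One equivalent of m-CPBA in CH2Cl2 at -78 °C gives the selenoxide F10. Warming in the presence of i-Pr2NH brings about syn-elimination to 23, which tautomerises to 24.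

**Further compounds**
F1 | step 11 | (3E,7R)-8-(2-{2-[4-(benzyloxy)-3-methoxyphenyl]ethyl}-1,3-dioxolan-2-yl)-7-[(tert-butyldimethylsilyl)oxy]oct-3-en-2-one | COc1cc(CCC2(C[C@H](O[Si](C)(C)C(C)(C)C)CC/C=C/C(C)=O)OCCO2)ccc1OCc1ccccc1
F2 | step 11 | dimethyl 2-(3-oxo-1-Z-butyl)malonate | COc1cc(CCC2(C[C@H](O[Si](C)(C)C(C)(C)C)CCC(CC(C)=O)C(C(=O)OC)C(=O)OC)OCCO2)ccc1OCc1ccccc1
F3 | step 11 | methyl 2,4-dioxo-6-Z-cyclohexane-1-carboxylate | COc1cc(CCC2(C[C@H](O[Si](C)(C)C(C)(C)C)CCC3CC(=O)CC(=O)C3C(=O)OC)OCCO2)ccc1OCc1ccccc1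
F4 | step 11 | 2,4-dioxo-6-Z-cyclohexane-1-carboxylic acid | COc1cc(CCC2(C[C@H](O[Si](C)(C)C(C)(C)C)CCC3CC(=O)CC(=O)C3C(=O)O)OCCO2)ccc1OCc1ccccc1
F5 | step 11 | 5-Z-cyclohexane-1,3-dione | COc1cc(CCC2(C[C@H](O[Si](C)(C)C(C)(C)C)CCC3CC(=O)CC(=O)C3)OCCO2)ccc1OCc1ccccc1
F6 | step 11 | 2-diazo-5-Z-cyclohexane-1,3-dione | COc1cc(CCC2(C[C@H](O[Si](C)(C)C(C)(C)C)CCC3CC(=O)C(=[N+]=[N-])C(=O)C3)OCCO2)ccc1OCc1ccccc1
F7 | step 12 | diallyl 2-[4-(benzyloxy)-3-oxo-1-Z-butyl]malonate | COc1cc(CCC2(C[C@H](O[Si](C)(C)C(C)(C)C)CCC(CC(=O)COCc3ccccc3)C(C(=O)OCC=C)C(=O)OCC=C)OCCO2)ccc1OCc1ccccc1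
F8 | step 12 | prop-2-en-1-yl 3-(benzyloxy)-2,4-dioxo-6-Z-cyclohexane-1-carboxylate | COc1cc(CCC2(C[C@H](O[Si](C)(C)C(C)(C)C)CCC3CC(=O)C(OCc4ccccc4)C(=O)C3C(=O)OCC=C)OCCO2)ccc1OCc1ccccc1
F9 | step 15 | 2-(benzyloxy)-3-methoxy-6-(phenylselanyl)-5-Z-cyclohex-2-en-1-one | COc1cc(CCC2(C[C@H](O[Si](C)(C)C(C)(C)C)CCC3CC(OC)=C(OCc4ccccc4)C(=O)C3[Se]c5ccccc5)OCCO2)ccc1OCc1ccccc1
F10 | step 15 | 2-(benzyloxy)-3-methoxy-6-(phenylseleninyl)-5-Z-cyclohex-2-en-1-one | COc1cc(CCC2(C[C@H](O[Si](C)(C)C(C)(C)C)CCC3CC(OC)=C(OCc4ccccc4)C(=O)C3[Se](=O)c5ccccc5)OCCO2)ccc1OCc1ccccc1
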